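**Retrosynthetic overview**
Feature: the seven-membered ring C5–C6–C7–C8–C9–C10–C1 is the sum of a diene C7=C6–C5=C1 oxygenated at C6 and a vinylcarbenoid C8–C9–C10 whose C8 carries the extra carbon C11. The five-membered ring is C1–C2–C3–C4–C5, with C1 quaternary (CH3), C4 the isopropyl carbinol, C6 the vanillate carbinol and C9 the free carbinol.
Key disconnection: C7–C8 and C1–C10, by rhodium-carbenoid cyclopropanation of the C6=C7 enol silane and Cope shift of the cis-divinylcyclopropane; this closes the seven-membered ring and sets quaternary C1.
Before: the diene from 3-methylcyclopentenone (α-bromination, ketal, lithiation/acetylation, enol silane); the vinyldiazoacetate from methyl acetoacetate.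
After: C5–H by protonation of the enol silane, isopropyl addition to unmasked C4, hydroxyl-directed reduction at C6, then C8 ester → C11 alcohol → asymmetric epoxidation → reductive epoxide opening (C8=C11, C9–OH), with the vanillate placed on C6 before the C9 hydroxyl is released.
Ring order: five-membered ring first (bought), seven-membered ring second (key step).

Key step: step 8

Assumption 1: the sense of induction of the prolinate catalyst with this 1,1-disubstituted enol silane is taken from its behaviour with monosubstituted alkenes, which points to Rh2(S-DOSP)4 for (R)-C1; if a first run shows the opposite sense, Rh2(R-DOSP)4 is used and nothing else changes.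
Assumption 2: the hydride reduction of step 10 is drawn for attack anti to the C1 methyl group; the C6 configuration at that stage does not matter, because C6 is re-oxidised in step 13.

**Route**

Step 1
Reactants: 1 3-methylcyclopent-2-en-1-one
Product: 3 2-bromo-3-methylcyclopent-2-en-1-one, via dibromoketone 2 (not isolated)
Conditions: Br2, CH2Cl2, 0 °C; then Et3N, 0 °C → rt
Reagents that add atoms: bromine, BrBr
Why: Bromine adds across the enone alkene and triethylamine removes HBr from the dibromide (bromination–dehydrobromination), leaving bromine on the α-carbon, the future C5.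

Step 2
Reactants: 3 2-bromo-3-methylcyclopent-2-en-1-one
Product: 4 6-bromo-7-methyl-1,4-dioxaspiro[4.4]non-6-ene
Conditions: HOCH2CH2OH, p-TsOH·H2O (cat.), benzene, reflux, Dean–Stark
Reagents that add atoms: ethylene glycol, OCCO
Why: Acid-catalysed ketalization with azeotropic removal of water should protect the future C4, and the α-bromine keeps the alkene from moving out of the tetrasubstituted position.

Step 3
Reactants: 4 6-bromo-7-methyl-1,4-dioxaspiro[4.4]non-6-ene
Product: 6 1-(7-methyl-1,4-dioxaspiro[4.4]non-6-en-6-yl)ethan-1-one, via vinyllithium 5 (not isolated)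
Conditions: n-BuLi, THF, −78 °C; then MeC(O)N(OMe)Me, −78 → 0 °C; H2O
Reagents that add atoms: N-methoxy-N-methylacetamide, CON(C)C(C)=O
Why: Bromine–lithium exchange gives the α-ketovinyl anion equivalent, and acylation by the Weinreb amide stops at the methyl ketone because the chelated tetrahedral adduct survives until work-up.

Step 4
Reactants: 6 1-(7-methyl-1,4-dioxaspiro[4.4]non-6-en-6-yl)ethan-1-one
Product: 8 siloxydiene tert-butyldimethyl{[1-(7-methyl-1,4-dioxaspiro[4.4]non-6-en-6-yl)ethenyl]oxy}silane, via lithium enolate 7 (not isolated)
Conditions: LiN(i-Pr)2 (LDA), THF, −78 °C; then TBSCl, DMPU, −78 → 0 °C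
Reagents that add atoms: tert-butyldimethylsilyl chloride, CC(C)(C)[Si](C)(C)Cl
Why: Kinetic deprotonation of the acetyl methyl group gives the cross-conjugated enolate, and O-silylation under non-acidic conditions (the allylic ketal is acid-labile) gives the 2-siloxydiene C7=C6(OSi)–C5=C1.

Step 5
Reactants: 9 methyl acetoacetate
Product: 10 methyl 2-diazo-3-oxobutanoate
Conditions: 4-acetamidobenzenesulfonyl azide, Et3N, MeCN, 0 °C → rt
Reagents that add atoms: 4-acetamidobenzenesulfonyl azide, CC(=O)Nc1ccc(cc1)S(=O)(=O)N=[N+]=[N-]
Why: Regitz diazo transfer to the active methylene group is a standard, high-yielding reaction of β-keto esters.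

Step 6
Reactants: 10 methyl 2-diazo-3-oxobutanoate
Product: 11 methyl 2-diazo-3-hydroxybutanoate
Conditions: NaBH4, MeOH, 0 °C
Reagents that add atoms: none
Why: Borohydride reduces the ketone and leaves the acceptor-stabilised diazo ester untouched.

Step 7
Reactants: 11 methyl 2-diazo-3-hydroxybutanoate
Product: 12 methyl 2-diazobut-3-enoate
Conditions: POCl3, Et3N, CH2Cl2, 0 °C; used at once as a cold hexanes solution
Reagents that add atoms: none
Why: Elimination through the dichlorophosphate gives the vinyldiazoacetate, which is handled cold and used immediately because it slowly cyclises to a pyrazole.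

Step 8
Reactants: 8 siloxydiene; 12 methyl 2-diazobut-3-enoate
Product: 14 hydroazulene diene ester (1R; C4 ketal; C5=C6 enol silane; C8=C9 with CO2Me on C8), via divinylcyclopropane 13 (not isolated)
Conditions: Rh2(S-DOSP)4 [dirhodium tetrakis((S)-N-(4-dodecylbenzenesulfonyl)prolinate)] (1 mol %), hexanes, −40 °C → rt, slow addition of 12 (2 equiv); then toluene, 80–110 °C
Reagents that add atoms: none
Why: The rhodium-bound vinylcarbenoid from 12 adds its carbon C8 across the terminal, siloxy-activated C6=C7 bond of 8 (concerted asynchronous cyclopropanation forming C7–C8 and C6–C8), and the cis-divinylcyclopropane 13 then undergoes a strain-driven 3,3-shift that breaks C6–C8 and forms C1–C10. This is the known tandem cyclopropanation/Cope rearrangement (formal 4+3 cycloaddition) of vinyldiazoacetates with siloxydienes and 1-vinylcycloalkenes under dirhodium prolinate catalysis. The seven-membered ring closes in the sigmatropic step through the boat transition state, the only geometry in which the two alkene termini can reach each other, so both ring alkenes come out cis. The quaternary centre C1 is controlled by the catalyst, which fixes the configuration of cyclopropane carbons C6 and C8, and the boat shift passes this on stereospecifically to give (R)-C1. The step needs attack at the 1,1-disubstituted enol silane and not at the tetrasubstituted ring alkene (secured by electron density and access), reaction at the carbenoid carbon and not at its vinyl terminus (favoured by hydrocarbon solvent and the prolinate ligands), and a cis relation of the two alkenyl groups (the usual outcome; a trans isomer can still reach the cis form on heating by reversible opening of the donor–acceptor C6–C8 bond). The methyl group on the C1 terminus points toward C7 in the boat and slows the shift, hence the heating stage, while the push–pull substitution of the breaking bond helps.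

Step 9
Reactants: 14 hydroazulene diene ester
Product: 15 trans-fused keto ketal ester (C6 ketone; C5–H anti to the C1 methyl)
Conditions: TBAF, AcOH (1:1.2), THF, −40 → 0 °C
Reagents that add atoms: none
Why: Fluoride cleaves the Si–O bond and acetic acid protonates the enolate on C5 under buffered, kinetically controlled conditions (no free base, so no β-elimination of the ketal oxygen and no migration of C8=C9), with protonation anti to the axial C1 methyl expected to give the trans-fused ketone, the ring fusion that the chair cycloheptenone also accommodates best.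

Step 10
Reactants: 15 trans-fused keto ketal ester
Product: 16 hydroxy ketal ester (C6–OH)
Conditions: NaBH4, MeOH/CH2Cl2, −20 °C
Reagents that add atoms: none
Why: Borohydride reduces the ketone chemoselectively in the presence of the enoate and the ketal, which masks C6 as a carbinol while C4 is elaborated.

Step 11
Reactants: 16 hydroxy ketal ester
Product: 17 hydroxy ketone (C4 ketone; C6–OH)
Conditions: PPTS (cat.), acetone/H2O (10:1), rt → 40 °C
Reagents that add atoms: water, O
Why: Mild acid-catalysed ketal hydrolysis unmasks the cyclopentanone, and the weak acid is chosen so that the β-hydroxy ketone neither dehydrates nor enolises toward C5.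

Step 12
Reactants: 17 hydroxy ketone
Product: 18 diol ester (C4 isopropyl carbinol; C6–OH)
Conditions: i-PrMgCl (3 equiv), LaCl3·2LiCl (1 equiv), THF, −20 → 0 °C
Reagents that add atoms: isopropylmagnesium chloride, CC(C)[Mg]Cl
Why: Lanthanum-promoted Grignard 1,2-addition suppresses enolisation and β-hydride reduction and is faster at the ketone than at the hindered enoate; the nucleophile should enter on the face of H5, away from C6 on the adjacent carbon and from the C1 methyl, which puts the C4 hydroxyl cis to the methyl group.

Step 13
Reactants: 18 diol ester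
Product: 19 aldol ester (C4 isopropyl carbinol; C6 ketone)
Conditions: Dess–Martin periodinane, NaHCO3, CH2Cl2, 0 °C → rt
Reagents that add atoms: none
Why: The periodinane oxidises only the secondary C6 carbinol under neutral conditions that spare the tertiary aldol from retro-aldol cleavage and dehydration.

Step 14
Reactants: 19 aldol ester
Product: 20 anti-diol ester (C6–OH anti to O4 and cis to H5)
Conditions: Me4NBH(OAc)3, MeCN/AcOH (1:1), −30 °C
Reagents that add atoms: none
Why: In this Evans–Saksena reduction the C4 hydroxyl exchanges onto boron and delivers hydride intramolecularly through a six-membered transition state to the C6 carbonyl face on the side of O4, which sets C6 as the 1,3-anti diol.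

Step 15
Reactants: 20 anti-diol ester
Product: 21 triol (C11 primary allylic alcohol; C8=C9)
Conditions: i-Bu2AlH (DIBAL-H, 5 equiv), CH2Cl2, −78 → 0 °C; aqueous KNaC4H4O6 work-up
Reagents that add atoms: none
Why: The aluminium hydride reduces the conjugated ester in the 1,2-sense to the allylic alcohol once the free hydroxyls have been deprotonated.

Step 16
Reactants: 21 triol
Product: 22 epoxy triol (C8–C9 epoxide on the face of H5)
Conditions: Ti(OiPr)4 (1.2 equiv), L-(+)-diethyl tartrate (1.4 equiv), t-BuOOH, 4 Å molecular sieves, CH2Cl2, −20 °C
Reagents that add atoms: tert-butyl hydroperoxide, CC(C)(C)OO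
Why: Sharpless asymmetric epoxidation of the primary allylic alcohol is reagent-controlled, and L-(+)-tartrate (the sense that gives 2S,3S epoxides from simple E-allylic alcohols) should deliver oxygen to the C8=C9 face anti to the C1 methyl, which fixes the C9–O configuration of the target.

Step 17
Reactants: 22 epoxy triol
Product: 23 epoxy iodide (C11–I)
Conditions: PPh3, I2, imidazole, THF, 0 °C
Reagents that add atoms: iodine, II
Why: The Appel reaction converts the primary alcohol selectively, since the secondary C6 and tertiary C4 hydroxyls are too hindered to form and displace an alkoxyphosphonium ion.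

Step 18
Reactants: 24 vanillic acid
Product: 26 4-[(tert-butyldimethylsilyl)oxy]-3-methoxybenzoic acid, via bis-silyl derivative 25 (not isolated)
Conditions: TBSCl (2.5 equiv), imidazole, DMF, rt; then AcOH/THF/H2O, rt
Reagents that add atoms: tert-butyldimethylsilyl chloride, CC(C)(C)[Si](C)(C)Cl
Why: Phenol and acid are both silylated, and the far more labile silyl ester is then hydrolysed selectively to leave the aryl silyl ether.

Step 19
Reactants: 23 epoxy iodide; 26 4-[(tert-butyldimethylsilyl)oxy]-3-methoxybenzoic acid
Product: 28 epoxy iodide vanillate (C6 ester), via mixed anhydride 27 (not isolated)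
Conditions: 2,4,6-Cl3C6H2COCl, Et3N, THF, rt; then 23, 4-(dimethylamino)pyridine (DMAP), toluene, rt → 40 °C
Reagents that add atoms: none
Why: Yamaguchi esterification acylates the only reactive hydroxyl, the secondary C6 carbinol, because the tertiary C4 hydroxyl is inert and the C9 oxygen is still locked in the epoxide.

Step 20
Reactants: 28 epoxy iodide vanillate
Product: 29 silyl-protected target (C8=C11 methylene; C9–OH)
Conditions: Zn dust, AcOH (2 equiv), EtOH, rt → 40 °C
Reagents that add atoms: none
Why: Zinc inserts into the C–I bond and the organozinc opens the adjacent epoxide by β-elimination (reductive epoxide opening), which gives the exocyclic alkene and the C9 carbinol with the C9–O bond, and so its configuration, untouched.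

Step 21
Reactants: 29 silyl-protected target
Product: 30 CNP0330487.1
Conditions: TBAF, AcOH, THF, 0 °C
Reagents that add atoms: none
Why: Buffered fluoride cleaves the aryl silyl ether rapidly and leaves the benzoate ester and the two free carbinols in place.

**Compound list**
1 | 3-methylcyclopent-2-en-1-one | CC1=CC(=O)CC1 | starting material
2 | trans-2,3-dibromo-3-methylcyclopentan-1-one (racemic; not isolated) | C[C@@]1(Br)CCC(=O)[C@H]1Br | intermediate
3 | 2-bromo-3-methylcyclopent-2-en-1-one | CC1=C(Br)C(=O)CC1 | intermediate
4 | 6-bromo-7-methyl-1,4-dioxaspiro[4.4]non-6-ene | CC1=C(Br)C2(CC1)OCCO2 | intermediate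
5 | (7-methyl-1,4-dioxaspiro[4.4]non-6-en-6-yl)lithium (not isolated) | [Li]C1=C(C)CCC12OCCO2 | intermediate
6 | 1-(7-methyl-1,4-dioxaspiro[4.4]non-6-en-6-yl)ethan-1-one | CC(=O)C1=C(C)CCC12OCCO2 | intermediate
7 | lithium enolate of 6 (not isolated) | [Li]OC(=C)C1=C(C)CCC12OCCO2 | intermediate
8 | siloxydiene, tert-butyldimethyl{[1-(7-methyl-1,4-dioxaspiro[4.4]non-6-en-6-yl)ethenyl]oxy}silane | C=C(O[Si](C)(C)C(C)(C)C)C1=C(C)CCC12OCCO2 | intermediate
9 | methyl acetoacetate | COC(=O)CC(C)=O | starting material
10 | methyl 2-diazo-3-oxobutanoate | COC(=O)C(=[N+]=[N-])C(C)=O | intermediate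
11 | methyl 2-diazo-3-hydroxybutanoate (racemic; the stereocentre is lost in step 7) | COC(=O)C(=[N+]=[N-])C(C)O | intermediate
12 | methyl 2-diazobut-3-enoate | C=CC(=[N+]=[N-])C(=O)OC | intermediate
13 | cis-divinylcyclopropane: methyl 2-(TBS-oxy)-1-ethenyl-2-(7-methyl-1,4-dioxaspiro[4.4]non-6-en-6-yl)cyclopropane-1-carboxylate, ethenyl and cyclopentenyl cis (not isolated) | COC(=O)[C@]1(C=C)C[C@@]1(O[Si](C)(C)C(C)(C)C)C2=C(C)CCC23OCCO3 | intermediate
14 | hydroazulene diene ester: (1R), C4 ethylene ketal, C5=C6 enol silane (C6–OTBS), C8=C9 with CO2Me on C8 | COC(=O)C1=CC[C@@]2(C)CCC3(OCCO3)C2=C(O[Si](C)(C)C(C)(C)C)C1 | intermediate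
15 | trans-fused keto ketal ester: C6 ketone, C5–H anti to C1–CH3, C4 ketal, C8=C9 enoate | COC(=O)C1=CC[C@@]2(C)CCC3(OCCO3)[C@@H]2C(=O)C1 | intermediate
16 | hydroxy ketal ester: C6–OH (drawn syn to C1–CH3), C4 ketal, enoate | COC(=O)C1=CC[C@@]2(C)CCC3(OCCO3)[C@@H]2[C@H](O)C1 | intermediate
17 | hydroxy ketone: C4 ketone, C6–OH, enoate | COC(=O)C1=CC[C@@]2(C)CCC(=O)[C@@H]2[C@H](O)C1 | intermediate
18 | diol ester: C4 isopropyl carbinol (OH cis to C1–CH3, isopropyl cis to H5), C6–OH, enoate | COC(=O)C1=CC[C@@]2(C)CC[C@@](O)(C(C)C)[C@@H]2[C@H](O)C1 | intermediate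
19 | aldol ester: C4 isopropyl carbinol, C6 ketone, enoate | COC(=O)C1=CC[C@@]2(C)CC[C@@](O)(C(C)C)[C@@H]2C(=O)C1 | intermediate
20 | anti-diol ester: C6–OH cis to H5 and anti to O4, enoate | COC(=O)C1=CC[C@@]2(C)CC[C@@](O)(C(C)C)[C@@H]2[C@@H](O)C1 | intermediate
21 | triol: C11 primary allylic alcohol on C8, C8=C9, C4 and C6 carbinols | OCC1=CC[C@@]2(C)CC[C@@](O)(C(C)C)[C@@H]2[C@@H](O)C1 | intermediate
22 | epoxy triol: C8–C9 epoxide on the face of H5, C11–OH | OC[C@]12O[C@H]1C[C@@]3(C)CC[C@@](O)(C(C)C)[C@@H]3[C@@H](O)C2 | intermediate
23 | epoxy iodide: C11–I, C8–C9 epoxide, C4 and C6 carbinols | IC[C@]12O[C@H]1C[C@@]3(C)CC[C@@](O)(C(C)C)[C@@H]3[C@@H](O)C2 | intermediate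
24 | vanillic acid | COc1cc(C(=O)O)ccc1O | starting material
25 | tert-butyldimethylsilyl 4-[(tert-butyldimethylsilyl)oxy]-3-methoxybenzoate (not isolated) | COc1cc(C(=O)O[Si](C)(C)C(C)(C)C)ccc1O[Si](C)(C)C(C)(C)C | intermediate
26 | 4-[(tert-butyldimethylsilyl)oxy]-3-methoxybenzoic acid | COc1cc(C(=O)O)ccc1O[Si](C)(C)C(C)(C)C | intermediate
27 | mixed anhydride of 26 with 2,4,6-trichlorobenzoic acid (not isolated) | COc1cc(C(=O)OC(=O)c2c(Cl)cc(Cl)cc2Cl)ccc1O[Si](C)(C)C(C)(C)C | intermediate
28 | epoxy iodide vanillate: C6 ester of 23 with 26 | IC[C@]12O[C@H]1C[C@@]3(C)CC[C@@](O)(C(C)C)[C@@H]3[C@@H](OC(=O)c4ccc(O[Si](C)(C)C(C)(C)C)c(OC)c4)C2 | intermediate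
29 | silyl-protected target: C8=C11 methylene, C9–OH, C6 O-TBS-vanillate, C4 carbinol | C=C1C[C@H](OC(=O)c2ccc(O[Si](C)(C)C(C)(C)C)c(OC)c2)[C@@H]2[C@](C)(CC[C@@]2(O)C(C)C)C[C@@H]1O | intermediate
30 | CNP0330487.1 | C=C1C[C@H](OC(=O)c2ccc(O)c(OC)c2)[C@@H]2[C@](C)(CC[C@@]2(O)C(C)C)C[C@@H]1O | target

**Step count**
Total: 21 steps. Longest linear sequence: 17 steps (steps 1–4, 8–17, 19–21).

**Steps most likely to fail**

Step 8. What may go wrong: the nucleophilic enol silane may attack the vinyl terminus of the carbenoid instead of being cyclopropanated; enantio- or cis/trans control may be low at the 1,1-disubstituted alkene; the Cope shift may stall at the methyl-bearing terminus. The fallback changes the carbenoid partner to the one with the broadest record in this tandem reaction; it sets out from 8 and 10 and comes back at 15. Diazo ketone 10 is O-silylated (TBSOTf, Et3N, CH2Cl2, 0 °C) to methyl 3-[(tert-butyldimethylsilyl)oxy]-2-diazobut-3-enoate F1, whose siloxy group blocks reaction at the vinyl terminus. With 8 and Rh2(S-PTAD)4 [dirhodium tetrakis((S)-(1-adamantyl)(N-phthalimido)acetate)] or its enantiomer in hexanes, followed by warming, it should give the bis(enol silane) hydroazulene F2, which carries a second siloxy group on C9. TBAF/AcOH then frees the C6 ketone and the C9/C8 β-keto ester, giving the diketo ester F3 (drawn as its C9 enol). The β-keto ester alone is deprotonated and triflated (NaH, PhNTf2, THF, 0 °C) to the C9 enol triflate F4, and formate reduction (Pd(OAc)2, PPh3, HCO2H, Et3N, DMF, 60 °C) removes the C9 oxygen to give keto ester 15.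

Step 9. What may go wrong: the methyl group and C10 flank the two faces of C5 almost symmetrically, so protonation of the ring-fusion carbon may show low or wrong facial selectivity. Equilibration with base is not a safe remedy, since it risks β-elimination of the ketal oxygen and migration of C8=C9 into conjugation. The fallback replaces substrate-controlled protonation by a reagent-controlled relay; it sets out from 19, carried through steps 10–13 as the mixture of C4/C5 diastereomers, and comes back at 19 as one isomer. The mixture is dehydrated (p-TsOH, benzene, 60 °C) to one compound, the C4=C5 enone F5. Corey–Bakshi–Shibata reduction with (S)-1-methyl-3,3-diphenyltetrahydro-3H-pyrrolo[1,2-c][1,3,2]oxazaborole and BH3·SMe2 should give the allylic alcohol F6 with the C6 hydroxyl on the face of the C1 methyl. Hydroxyl-directed epoxidation (VO(acac)2, t-BuOOH, CH2Cl2) places the epoxide oxygen on the same face, which is the C4–O configuration of the target, and gives the epoxy alcohol F7. Dess–Martin oxidation gives the epoxy ketone F8. SmI2 (THF/MeOH, −78 °C) then cleaves the C5–O bond, and protonation of the enolate returns aldol 19; its C5 configuration is now governed by the neighbouring C4 centre (C6 trans to isopropyl, O4–H···O6 hydrogen bond).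

Step 12. What may go wrong: enolisation of the α-branched cyclopentanone, β-hydride reduction by the secondary Grignard reagent, retro-aldol cleavage of the β-alkoxide, or competing attack on the ester. The fallback uses a smaller sp2 nucleophile without β-hydrogens and then saturates it; it sets out from 17 and comes back at 18. Addition of CH2=C(CH3)MgBr with LaCl3·2LiCl (THF, −20 °C) should give the isopropenyl carbinol F9 with the same facial sense. Hydrogenation with RhCl(PPh3)3 (H2, benzene, rt) reduces the 1,1-disubstituted alkene in preference to the trisubstituted enoate and gives diol ester 18.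

**Further compounds**
F1 | step 8 | methyl 3-[(tert-butyldimethylsilyl)oxy]-2-diazobut-3-enoate | C=C(O[Si](C)(C)C(C)(C)C)C(=[N+]=[N-])C(=O)OC
F2 | step 8 | bis(enol silane) hydroazulene: as 14 with a second OTBS on C9 | COC(=O)C1=C(O[Si](C)(C)C(C)(C)C)C[C@@]2(C)CCC3(OCCO3)C2=C(O[Si](C)(C)C(C)(C)C)C1
F3 | step 8 | diketo ester (C6 ketone, C9 enol of the β-keto ester, C4 ketal) | COC(=O)C1=C(O)C[C@@]2(C)CCC3(OCCO3)[C@@H]2C(=O)C1
F4 | step 8 | C9 enol triflate of F3 | COC(=O)C1=C(OS(=O)(=O)C(F)(F)F)C[C@@]2(C)CCC3(OCCO3)[C@@H]2C(=O)C1
F5 | step 9 | C4=C5 enone (C4 isopropyl, C6 ketone, enoate) | COC(=O)C1=CC[C@@]2(C)CCC(C(C)C)=C2C(=O)C1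
F6 | step 9 | allylic alcohol (C6–OH on the face of C1–CH3, C4=C5) | COC(=O)C1=CC[C@@]2(C)CCC(C(C)C)=C2[C@H](O)C1
F7 | step 9 | epoxy alcohol (C4–C5 epoxide and C6–OH on the face of C1–CH3) | COC(=O)C1=CC[C@@]2(C)CC[C@]3(C(C)C)O[C@]23[C@H](O)C1
F8 | step 9 | epoxy ketone (C4–C5 epoxide, C6 ketone) | COC(=O)C1=CC[C@@]2(C)CC[C@]3(C(C)C)O[C@]23C(=O)C1
F9 | step 12 | isopropenyl carbinol (C4 2-propenyl carbinol, C6–OH, enoate) | COC(=O)C1=CC[C@@]2(C)CC[C@@](O)(C(C)=C)[C@@H]2[C@H](O)C1
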